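**Conserved count.** Every unit of substrate charged stands as substrate, as target, or as something past target, so 100 percent minus the two readings counts what has gone past. By the last reading that remainder is 10.9% in dusk and 17.5% in autumn, while target falls.

| flask | substrate | reagent in the second phase | remark | time | volume of the second phase over the first |
|---|---|---|---|---|---|
| dusk | 1 M | 0.40 equiv | run made earlier |  |  |
| autumn | 1 M | 0.60 equiv | run made earlier |  |  |
| flask | 1.0 M | 0.800 equiv |  | 5.0 h | 0.50 |

| run | time / h | target / % | substrate / % |
|---|---|---|---|
| dusk | 0.250 | 5.8 | 93.8 |
| dusk | 0.833 | 10.1 | 86.6 |
| dusk | 1.33 | 9.9 | 85.9 |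
| dusk | 2.00 | 8.7 | 85.2 |
| dusk | 3.00 | 6.8 | 84.3 |
| dusk | 4.00 | 4.9 | 84.2 |
| autumn | 0.250 | 8.0 | 91.6 |
| autumn | 0.833 | 13.3 | 81.6 |
| autumn | 1.33 | 11.7 | 79.9 |
| autumn | 2.00 | 9.7 | 77.3 |
| autumn | 3.00 | 8.7 | 76.0 |
| autumn | 4.00 | 7.2 | 75.3 |

(scatter of a reading: 0.5 percentage points)

- in the second phase: reagent in the second phase; everything else is in the first
- charges count per volume of the first phase; a concentration in a rate is the amount of a species over the volume of its own phase; every rate counts per litre of the first phase
- the earlier runs hold the two phases in the same ratio of volumes as the flask asked about

- the target standing at 5.0 h, as a percentage of the substrate charged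
- the change that raises the amount of target at 5.0 h, in percent of the substrate charged most ("none" if none brings more than 2 percentage points) (eta / epsilon / none)
- amount of target at 5.0 h, in percent of the substrate charged, after eta

- eta: doubling the amount of reagent in the second phase, all else as stated
- epsilon: doubling the transfer coefficient of the reagent in the second phase, all else as stated

**Two times.** Target has its highest reading at 0.833 h in both runs. Both runs together, from that reading to the last, give 4.80 h for the target lifetime, the apparent time, read off these runs, in which target falls by a factor of e after its highest reading. The rise, taken as the time of that highest reading, is shorter than this lifetime by a factor of 5.76, so the estimate below treats a late reading as a peak height discounted by the lifetime.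

**Own reckoning.** Dusk, autumn and the flask step evenly in the charge of reagent in the second phase, so the peak readings, carried one step past autumn, give an estimated peak of 16.5% for the flask. Discounted from 0.833 h to 5.0 h, that leaves 6.93%.

**The forecast.** The forecast gives 7%, names eta as best with 11%, and argues that “Doubling the reagent nearly doubles formation”.

**The result.** The flask holds 5.99% at 5.0 h, so the own reckoning stands 0.94 percentage points high. Doubling the reagent in the second phase changes target in the flask by −0.94 points, to 5.04%, and doubling its transfer coefficient changes it by −0.08 points; the best change is none.

    reagent in the reaction phase ⇌ reagent in the second phase, rate k1*([reagent in the reaction phase] - [reagent in the second phase]/K1) per volume of the first phase (partition coefficient = 1.80, kL = 0.110 min⁻¹)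
    substrate + reagent in the reaction phase ⇌ target (K = 1.10 M⁻¹, k = 0.0370 M⁻¹ min⁻¹)
    reagent in the reaction phase + target → over-reacted product (k = 0.0550 M⁻¹ min⁻¹)
    reagent in the reaction phase → decomposition product (k = 2.60 × 10⁻⁵ min⁻¹)

**Lifetime used.** Counted back from 5.99% with 4.80 h, the lifetime gives 10.1% for the flask at 2.50 h; the flask holds 9.71%. The same count gives 11.2% for the neighbour read at 2.0 h, which holds 11.1%. Target in the flask stands low at 5.0 h because it runs back to substrate and reagent in the reaction phase and goes on to over-reacted product. Against 5.99%, the flask holds 29.8% without the way back and 24.3% without the over-reaction.

The earlier runs and the new flask were generated by integration for substances that don't exist, and the scatter is random.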